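**Retrosynthetic overview**

1. Target 36 ⇐ Pinnick oxidation of bicyclic aldehyde 35 ⇐ intramolecular Diels–Alder (IMDA) of the open-chain (2E,4Z,6S,7E,9E,11E,13E)-hexaenal 34. This one step makes the C3–C7 and C2–C10 bonds, so the cyclohexene and the cyclopentene close together and last.
2. 34 ⇐ C7 aldehyde 20 by three E-selective Wittig / DIBAL / MnO2 cycles (Me, Et, Me) and a benzylphosphonate HWE.
3. 20 ⇐ (2E,4Z)-hydroxy dienoate 15 ⇐ Wittig opening of lactol 12 ⇐ unsaturated δ-lactone 11, whose ring fixes the (4Z)-trisubstituted tether olefin.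
4. 11 ⇐ key C4–C5 bond: intermolecular aldol of the lithium enolate of ethyl butanoate (5) with aldehyde 4 from (S)-Roche ester (1), then lactonisation and dehydration.
5. Ring order: temporary δ-lactone (steps 5–6, opened in step 8), then cyclohexene + cyclopentene simultaneously (step 25).

Assumption and notation: open-chain compounds are numbered C1–C14 from the future carboxyl carbon; TBS = tert-butyldimethylsilyl, TBDPS = tert-butyldiphenylsilyl; ylides 13 and 24 and phosphonate 31 are taken as purchased (24 can otherwise be made from ethyl 2-bromobutanoate and PPh3).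

**Route**

Step 1
Reactants: 1 methyl (S)-3-hydroxy-2-methylpropanoate ((S)-Roche ester)
Product: 2 methyl (S)-3-(TBSO)-2-methylpropanoate
Conditions: TBSCl, imidazole, CH2Cl2, 0 °C → rt
Reagents that add atoms: tert-butyldimethylsilyl chloride, CC(C)(C)[Si](C)(C)Cl
Why: Imidazole-promoted silylation of the primary alcohol; the stereocentre (the future C6, taken from the chiral pool) is not touched.

Step 2
Reactants: 2 methyl (S)-3-(TBSO)-2-methylpropanoate
Product: 3 (R)-3-(TBSO)-2-methylpropan-1-ol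
Conditions: DIBAL-H (2.3 equiv), CH2Cl2, −78 → 0 °C; Rochelle salt
Reagents that add atoms: none
Why: DIBAL ester reduction to the primary alcohol; the stereocentre is unchanged (the descriptor changes only through CIP priorities).

Step 3
Reactants: 3 (R)-3-(TBSO)-2-methylpropan-1-ol
Product: 4 (S)-3-(TBSO)-2-methylpropanal
Conditions: TEMPO (cat.), PhI(OAc)2, CH2Cl2, rt; used crude
Reagents that add atoms: none
Why: TEMPO/PhI(OAc)2 oxidation stops at the aldehyde and is base-free, so the α-methyl aldehyde is not epimerised.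

Step 4
Reactants: 4 (S)-3-(TBSO)-2-methylpropanal; 5 ethyl butanoate
Product: 7 ethyl (4S)-5-(TBSO)-2-ethyl-3-hydroxy-4-methylpentanoate (C2/C3 epimer mixture), via lithium enolate of ethyl butanoate 6 (not isolated)
Conditions: LDA, THF, −78 °C, 5; then 4, −78 °C, 30 min; AcOH quench
Reagents that add atoms: none
Why: Directed lithium-enolate aldol addition forms the C4–C5 bond and joins the two fragments; it is fast at −78 °C, leaves the existing stereocentre intact, and the two new centres (mixture) are both erased in step 6.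

Step 5
Reactants: 7 ethyl (4S)-5-(TBSO)-2-ethyl-3-hydroxy-4-methylpentanoate
Product: 9 (5S)-3-ethyl-4-hydroxy-5-methyltetrahydro-2H-pyran-2-one, via diol ester 8 (not isolated)
Conditions: 48% aq. HF, MeCN, 0 °C → rt; then TsOH (cat.), PhMe, 50 °C
Reagents that add atoms: none
Why: Desilylation frees the primary alcohol, which closes the six-membered lactone by acid-catalysed transesterification (lactonisation).

Step 6
Reactants: 9 (5S)-3-ethyl-4-hydroxy-5-methyltetrahydro-2H-pyran-2-one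
Product: 11 (R)-3-ethyl-5-methyl-5,6-dihydro-2H-pyran-2-one, via mesylate 10 (not isolated)
Conditions: MsCl, Et3N, CH2Cl2, 0 °C; then DBU, 0 °C → rt
Reagents that add atoms: none
Why: Mesylation and E1cB elimination give the conjugated endocyclic olefin, which the ring forces to be cis (the future 4Z olefin); the γ-stereocentre is not deprotonated by DBU under these conditions.

Step 7
Reactants: 11 (R)-3-ethyl-5-methyl-5,6-dihydro-2H-pyran-2-one
Product: 12 (5R)-3-ethyl-5-methyl-5,6-dihydro-2H-pyran-2-ol (anomer mixture)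
Conditions: DIBAL-H (1.05 equiv), CH2Cl2, −78 °C; MeOH, Rochelle salt
Reagents that add atoms: none
Why: Partial DIBAL reduction of the lactone stops at the lactol at −78 °C (1,2-reduction; olefin and stereocentre untouched).

Step 8
Reactants: 12 (5R)-3-ethyl-5-methyl-5,6-dihydro-2H-pyran-2-ol; 13 ethyl 2-(triphenylphosphoranylidene)propanoate
Product: 15 ethyl (2E,4Z,6R)-4-ethyl-7-hydroxy-2,6-dimethylhepta-2,4-dienoate, via open-chain hydroxy enal 14 (not isolated)
Conditions: PhMe, PhCO2H (cat.), 70 °C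
Reagents that add atoms: none
Why: Wittig olefination of the ring-opened lactol tautomer; the stabilised α-methyl ylide gives the (2E) olefin and the (4Z) geometry is carried over from the ring.

Step 9
Reactants: 15 ethyl (2E,4Z,6R)-4-ethyl-7-hydroxy-2,6-dimethylhepta-2,4-dienoate
Product: 16 ethyl (2E,4Z,6R)-7-(TBSO)-4-ethyl-2,6-dimethylhepta-2,4-dienoate
Conditions: TBSCl, imidazole, CH2Cl2, rt
Reagents that add atoms: tert-butyldimethylsilyl chloride, CC(C)(C)[Si](C)(C)Cl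
Why: Silylation of the primary C7 alcohol so that the ester can be reduced without a free diol.

Step 10
Reactants: 16 ethyl (2E,4Z,6R)-7-(TBSO)-4-ethyl-2,6-dimethylhepta-2,4-dienoate
Product: 17 (2E,4Z,6R)-7-(TBSO)-4-ethyl-2,6-dimethylhepta-2,4-dien-1-ol
Conditions: DIBAL-H (2.5 equiv), CH2Cl2, −78 °C; Rochelle salt
Reagents that add atoms: none
Why: DIBAL 1,2-reduction of the dienoate masks the future dienophile as a dienol, so that C6–H is not acidified when C7 later becomes an aldehyde.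

Step 11
Reactants: 17 (2E,4Z,6R)-7-(TBSO)-4-ethyl-2,6-dimethylhepta-2,4-dien-1-ol
Product: 18 tert-butyl{[(2E,4Z,6R)-7-(TBSO)-4-ethyl-2,6-dimethylhepta-2,4-dien-1-yl]oxy}diphenylsilane
Conditions: TBDPSCl, imidazole, DMAP (cat.), CH2Cl2, rt
Reagents that add atoms: tert-butyldiphenylsilyl chloride, CC(C)(C)[Si](Cl)(c1ccccc1)c1ccccc1
Why: Silylation with the acid-stable TBDPS group gives two primary silyl ethers that can be told apart.

Step 12
Reactants: 18 tert-butyl{[(2E,4Z,6R)-7-(TBSO)-4-ethyl-2,6-dimethylhepta-2,4-dien-1-yl]oxy}diphenylsilane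
Product: 19 (2R,3Z,5E)-7-(TBDPSO)-4-ethyl-2,6-dimethylhepta-3,5-dien-1-ol
Conditions: PPTS (cat.), MeOH, rt
Reagents that add atoms: none
Why: Acid-catalysed methanolysis cleaves the primary TBS ether about a hundred times faster than the primary TBDPS ether (selective desilylation).

Step 13
Reactants: 19 (2R,3Z,5E)-7-(TBDPSO)-4-ethyl-2,6-dimethylhepta-3,5-dien-1-ol
Product: 20 (2R,3Z,5E)-7-(TBDPSO)-4-ethyl-2,6-dimethylhepta-3,5-dienal
Conditions: TEMPO (cat.), PhI(OAc)2, CH2Cl2, 0 °C → rt; used at once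
Reagents that add atoms: none
Why: Base-free TEMPO oxidation to the aldehyde; allylic strain across the Z olefin keeps the α C–H in the olefin plane, which slows enolisation into conjugation.

Step 14
Reactants: 20 (2R,3Z,5E)-7-(TBDPSO)-4-ethyl-2,6-dimethylhepta-3,5-dienal; 13 ethyl 2-(triphenylphosphoranylidene)propanoate
Product: 21 ethyl (2E,4R,5Z,7E)-9-(TBDPSO)-6-ethyl-2,4,8-trimethylnona-2,5,7-trienoate
Conditions: CH2Cl2, rt → 40 °C
Reagents that add atoms: none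
Why: Wittig reaction with a stabilised α-methyl ylide under neutral conditions gives the E-trisubstituted C7=C8 olefin without epimerising C6.

Step 15
Reactants: 21 ethyl (2E,4R,5Z,7E)-9-(TBDPSO)-6-ethyl-2,4,8-trimethylnona-2,5,7-trienoate
Product: 22 (2E,4R,5Z,7E)-9-(TBDPSO)-6-ethyl-2,4,8-trimethylnona-2,5,7-trien-1-ol
Conditions: DIBAL-H (2.3 equiv), CH2Cl2, −78 °C; Rochelle salt
Reagents that add atoms: none
Why: DIBAL 1,2-reduction of the enoate to the allylic alcohol; silyl ether and olefins are inert.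

Step 16
Reactants: 22 (2E,4R,5Z,7E)-9-(TBDPSO)-6-ethyl-2,4,8-trimethylnona-2,5,7-trien-1-ol
Product: 23 (2E,4R,5Z,7E)-9-(TBDPSO)-6-ethyl-2,4,8-trimethylnona-2,5,7-trienal
Conditions: MnO2 (excess), CH2Cl2, rt
Reagents that add atoms: none
Why: Chemoselective MnO2 oxidation of the allylic alcohol to the enal with retention of olefin geometry.

Step 17
Reactants: 23 (2E,4R,5Z,7E)-9-(TBDPSO)-6-ethyl-2,4,8-trimethylnona-2,5,7-trienal; 24 ethyl 2-(triphenylphosphoranylidene)butanoate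
Product: 25 ethyl (2E,4E,6S,7Z,9E)-11-(TBDPSO)-2,8-diethyl-4,6,10-trimethylundeca-2,4,7,9-tetraenoate
Conditions: PhMe, 60 °C, dark
Reagents that add atoms: none
Why: Wittig reaction with the stabilised α-ethyl ylide installs the E C9=C10 olefin bearing the ethyl branch.

Step 18
Reactants: 25 ethyl (2E,4E,6S,7Z,9E)-11-(TBDPSO)-2,8-diethyl-4,6,10-trimethylundeca-2,4,7,9-tetraenoate
Product: 26 (2E,4E,6S,7Z,9E)-11-(TBDPSO)-2,8-diethyl-4,6,10-trimethylundeca-2,4,7,9-tetraen-1-ol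
Conditions: DIBAL-H (2.3 equiv), CH2Cl2, −78 °C; Rochelle salt
Reagents that add atoms: none
Why: DIBAL 1,2-reduction of the dienoate to the dienol.

Step 19
Reactants: 26 (2E,4E,6S,7Z,9E)-11-(TBDPSO)-2,8-diethyl-4,6,10-trimethylundeca-2,4,7,9-tetraen-1-ol
Product: 27 (2E,4E,6S,7Z,9E)-11-(TBDPSO)-2,8-diethyl-4,6,10-trimethylundeca-2,4,7,9-tetraenal
Conditions: MnO2 (excess), CH2Cl2, rt
Reagents that add atoms: none
Why: MnO2 allylic oxidation to the dienal.

Step 20
Reactants: 27 (2E,4E,6S,7Z,9E)-11-(TBDPSO)-2,8-diethyl-4,6,10-trimethylundeca-2,4,7,9-tetraenal; 13 ethyl 2-(triphenylphosphoranylidene)propanoate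
Product: 28 ethyl (2E,4E,6E,8S,9Z,11E)-13-(TBDPSO)-4,10-diethyl-2,6,8,12-tetramethyltrideca-2,4,6,9,11-pentaenoate
Conditions: PhMe, 60 °C, dark
Reagents that add atoms: none
Why: Third Wittig reaction with the stabilised α-methyl ylide gives the E C11=C12 olefin.

Step 21
Reactants: 28 ethyl (2E,4E,6E,8S,9Z,11E)-13-(TBDPSO)-4,10-diethyl-2,6,8,12-tetramethyltrideca-2,4,6,9,11-pentaenoate
Product: 29 (2E,4E,6E,8S,9Z,11E)-13-(TBDPSO)-4,10-diethyl-2,6,8,12-tetramethyltrideca-2,4,6,9,11-pentaen-1-ol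
Conditions: DIBAL-H (2.3 equiv), CH2Cl2, −78 °C; Rochelle salt
Reagents that add atoms: none
Why: DIBAL 1,2-reduction of the trienoate to the trienol.

Step 22
Reactants: 29 (2E,4E,6E,8S,9Z,11E)-13-(TBDPSO)-4,10-diethyl-2,6,8,12-tetramethyltrideca-2,4,6,9,11-pentaen-1-ol
Product: 30 (2E,4E,6E,8S,9Z,11E)-13-(TBDPSO)-4,10-diethyl-2,6,8,12-tetramethyltrideca-2,4,6,9,11-pentaenal
Conditions: MnO2 (excess), CH2Cl2, rt, dark
Reagents that add atoms: none
Why: MnO2 allylic oxidation to the trienal.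

Step 23
Reactants: 30 (2E,4E,6E,8S,9Z,11E)-13-(TBDPSO)-4,10-diethyl-2,6,8,12-tetramethyltrideca-2,4,6,9,11-pentaenal; 31 diethyl benzylphosphonate
Product: 32 tert-butyl{[(2E,4Z,6S,7E,9E,11E,13E)-4,10-diethyl-2,6,8,12-tetramethyl-14-phenyltetradeca-2,4,7,9,11,13-hexaen-1-yl]oxy}diphenylsilane
Conditions: NaH, 15-crown-5 (cat.), THF, 0 °C; then 30, 0 °C → rt
Reagents that add atoms: none
Why: Horner–Wadsworth–Emmons olefination with the benzylphosphonate anion gives the E-styryl olefin; no acidic site of the substrate is within reach of the base.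

Step 24
Reactants: 32 tert-butyl{[(2E,4Z,6S,7E,9E,11E,13E)-4,10-diethyl-2,6,8,12-tetramethyl-14-phenyltetradeca-2,4,7,9,11,13-hexaen-1-yl]oxy}diphenylsilane
Product: 33 (2E,4Z,6S,7E,9E,11E,13E)-4,10-diethyl-2,6,8,12-tetramethyl-14-phenyltetradeca-2,4,7,9,11,13-hexaen-1-ol
Conditions: TBAF, THF, 0 °C → rt, dark
Reagents that add atoms: none
Why: Fluoride desilylation frees the dienylic alcohol without touching the polyene.

Step 25
Reactants: 33 (2E,4Z,6S,7E,9E,11E,13E)-4,10-diethyl-2,6,8,12-tetramethyl-14-phenyltetradeca-2,4,7,9,11,13-hexaen-1-ol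
Product: 35 (1R,3aR,4R,5S,7aS)-3,5-diethyl-1,4,7-trimethyl-5-[(1E,3E)-2-methyl-4-phenylbuta-1,3-dien-1-yl]-3a,4,5,7a-tetrahydro-1H-indene-4-carbaldehyde, via linear hexaenal 34 (not isolated)
Conditions: MnO2 (excess), CH2Cl2, rt; filter; PhMe, BHT, 50 °C, dark
Reagents that add atoms: none
Why: MnO2 oxidation unmasks the (2E)-enal dienophile and a type-1 intramolecular Diels–Alder follows. The Z-olefin tether holds it over the C7–C10 diene. The diene face is set by C6, whose C–H eclipses the C8 methyl (A1,3 strain), and the formyl group is endo, which gives the trans-fused ring and sets C3a, C4, C5 and C7a in one step.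

Step 26
Reactants: 35 (1R,3aR,4R,5S,7aS)-3,5-diethyl-1,4,7-trimethyl-5-[(1E,3E)-2-methyl-4-phenylbuta-1,3-dien-1-yl]-3a,4,5,7a-tetrahydro-1H-indene-4-carbaldehyde
Product: 36 (1R,3aR,4R,5S,7aS)-3,5-diethyl-1,4,7-trimethyl-5-[(1E,3E)-2-methyl-4-phenylbuta-1,3-dien-1-yl]-3a,4,5,7a-tetrahydro-1H-indene-4-carboxylic acid (target)
Conditions: NaClO2, NaH2PO4, 2-methyl-2-butene (large excess), t-BuOH/THF/H2O, 0 °C → rt
Reagents that add atoms: sodium chlorite, [Na+].[O-]Cl=O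
Why: Pinnick oxidation converts the hindered, non-enolisable aldehyde to the acid; the scavenger takes up HOCl so the olefins are spared and no stereocentre is at risk.

**Compound list**

1 | methyl (S)-3-hydroxy-2-methylpropanoate ((S)-Roche ester) | COC(=O)[C@@H](C)CO | starting material
2 | methyl (S)-3-(TBSO)-2-methylpropanoate | COC(=O)[C@@H](C)CO[Si](C)(C)C(C)(C)C | intermediate
3 | (R)-3-(TBSO)-2-methylpropan-1-ol | OC[C@@H](C)CO[Si](C)(C)C(C)(C)C | intermediate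
4 | (S)-3-(TBSO)-2-methylpropanal | O=C[C@@H](C)CO[Si](C)(C)C(C)(C)C | intermediate
5 | ethyl butanoate | CCCC(=O)OCC | starting material
6 | lithium enolate of ethyl butanoate (lithium 1-ethoxybut-1-en-1-olate) | CCC=C([O-])OCC.[Li+] | intermediate (not isolated)
7 | ethyl (4S)-5-(TBSO)-2-ethyl-3-hydroxy-4-methylpentanoate (C2/C3 epimer mixture) | CCOC(=O)C(CC)C(O)[C@@H](C)CO[Si](C)(C)C(C)(C)C | intermediate
8 | ethyl (4S)-2-ethyl-3,5-dihydroxy-4-methylpentanoate (diol ester) | CCOC(=O)C(CC)C(O)[C@@H](C)CO | intermediate (not isolated)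
9 | (5S)-3-ethyl-4-hydroxy-5-methyltetrahydro-2H-pyran-2-one (C3/C4 epimer mixture) | CCC1C(O)[C@@H](C)COC1=O | intermediate
10 | (5S)-3-ethyl-5-methyl-2-oxotetrahydro-2H-pyran-4-yl methanesulfonate (mesylate) | CCC1C(OS(C)(=O)=O)[C@@H](C)COC1=O | intermediate (not isolated)
11 | (R)-3-ethyl-5-methyl-5,6-dihydro-2H-pyran-2-one | CCC1=C[C@@H](C)COC1=O | intermediate
12 | (5R)-3-ethyl-5-methyl-5,6-dihydro-2H-pyran-2-ol (anomer mixture) | CCC1=C[C@@H](C)COC1O | intermediate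
13 | ethyl 2-(triphenylphosphoranylidene)propanoate | CCOC(=O)C(C)=P(c1ccccc1)(c1ccccc1)c1ccccc1 | starting material
14 | (2Z,4R)-2-ethyl-5-hydroxy-4-methylpent-2-enal (open-chain hydroxy enal) | O=C/C(CC)=C\[C@@H](C)CO | intermediate (not isolated)
15 | ethyl (2E,4Z,6R)-4-ethyl-7-hydroxy-2,6-dimethylhepta-2,4-dienoate | CCOC(=O)/C(C)=C/C(CC)=C\[C@@H](C)CO | intermediate
16 | ethyl (2E,4Z,6R)-7-(TBSO)-4-ethyl-2,6-dimethylhepta-2,4-dienoate | CCOC(=O)/C(C)=C/C(CC)=C\[C@@H](C)CO[Si](C)(C)C(C)(C)C | intermediate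
17 | (2E,4Z,6R)-7-(TBSO)-4-ethyl-2,6-dimethylhepta-2,4-dien-1-ol | OC/C(C)=C/C(CC)=C\[C@@H](C)CO[Si](C)(C)C(C)(C)C | intermediate
18 | tert-butyl{[(2E,4Z,6R)-7-(TBSO)-4-ethyl-2,6-dimethylhepta-2,4-dien-1-yl]oxy}diphenylsilane | CC(C)(C)[Si](OC/C(C)=C/C(CC)=C\[C@@H](C)CO[Si](C)(C)C(C)(C)C)(c1ccccc1)c1ccccc1 | intermediate
19 | (2R,3Z,5E)-7-(TBDPSO)-4-ethyl-2,6-dimethylhepta-3,5-dien-1-ol | CC(C)(C)[Si](OC/C(C)=C/C(CC)=C\[C@@H](C)CO)(c1ccccc1)c1ccccc1 | intermediate
20 | (2R,3Z,5E)-7-(TBDPSO)-4-ethyl-2,6-dimethylhepta-3,5-dienal | CC(C)(C)[Si](OC/C(C)=C/C(CC)=C\[C@@H](C)C=O)(c1ccccc1)c1ccccc1 | intermediate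
21 | ethyl (2E,4R,5Z,7E)-9-(TBDPSO)-6-ethyl-2,4,8-trimethylnona-2,5,7-trienoate | CC(C)(C)[Si](OC/C(C)=C/C(CC)=C\[C@@H](C)/C=C(C)/C(=O)OCC)(c1ccccc1)c1ccccc1 | intermediate
22 | (2E,4R,5Z,7E)-9-(TBDPSO)-6-ethyl-2,4,8-trimethylnona-2,5,7-trien-1-ol | CC(C)(C)[Si](OC/C(C)=C/C(CC)=C\[C@@H](C)/C=C(C)/CO)(c1ccccc1)c1ccccc1 | intermediate
23 | (2E,4R,5Z,7E)-9-(TBDPSO)-6-ethyl-2,4,8-trimethylnona-2,5,7-trienal | CC(C)(C)[Si](OC/C(C)=C/C(CC)=C\[C@@H](C)/C=C(C)/C=O)(c1ccccc1)c1ccccc1 | intermediate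
24 | ethyl 2-(triphenylphosphoranylidene)butanoate | CCOC(=O)C(CC)=P(c1ccccc1)(c1ccccc1)c1ccccc1 | starting material
25 | ethyl (2E,4E,6S,7Z,9E)-11-(TBDPSO)-2,8-diethyl-4,6,10-trimethylundeca-2,4,7,9-tetraenoate | CC(C)(C)[Si](OC/C(C)=C/C(CC)=C\[C@@H](C)/C=C(C)/C=C(CC)/C(=O)OCC)(c1ccccc1)c1ccccc1 | intermediate
26 | (2E,4E,6S,7Z,9E)-11-(TBDPSO)-2,8-diethyl-4,6,10-trimethylundeca-2,4,7,9-tetraen-1-ol | CC(C)(C)[Si](OC/C(C)=C/C(CC)=C\[C@@H](C)/C=C(C)/C=C(CC)/CO)(c1ccccc1)c1ccccc1 | intermediate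
27 | (2E,4E,6S,7Z,9E)-11-(TBDPSO)-2,8-diethyl-4,6,10-trimethylundeca-2,4,7,9-tetraenal | CC(C)(C)[Si](OC/C(C)=C/C(CC)=C\[C@@H](C)/C=C(C)/C=C(CC)/C=O)(c1ccccc1)c1ccccc1 | intermediate
28 | ethyl (2E,4E,6E,8S,9Z,11E)-13-(TBDPSO)-4,10-diethyl-2,6,8,12-tetramethyltrideca-2,4,6,9,11-pentaenoate | CC(C)(C)[Si](OC/C(C)=C/C(CC)=C\[C@@H](C)/C=C(C)/C=C(CC)/C=C(C)/C(=O)OCC)(c1ccccc1)c1ccccc1 | intermediate
29 | (2E,4E,6E,8S,9Z,11E)-13-(TBDPSO)-4,10-diethyl-2,6,8,12-tetramethyltrideca-2,4,6,9,11-pentaen-1-ol | CC(C)(C)[Si](OC/C(C)=C/C(CC)=C\[C@@H](C)/C=C(C)/C=C(CC)/C=C(C)/CO)(c1ccccc1)c1ccccc1 | intermediate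
30 | (2E,4E,6E,8S,9Z,11E)-13-(TBDPSO)-4,10-diethyl-2,6,8,12-tetramethyltrideca-2,4,6,9,11-pentaenal | CC(C)(C)[Si](OC/C(C)=C/C(CC)=C\[C@@H](C)/C=C(C)/C=C(CC)/C=C(C)/C=O)(c1ccccc1)c1ccccc1 | intermediate
31 | diethyl benzylphosphonate | CCOP(=O)(Cc1ccccc1)OCC | starting material
32 | tert-butyl{[(2E,4Z,6S,7E,9E,11E,13E)-4,10-diethyl-2,6,8,12-tetramethyl-14-phenyltetradeca-2,4,7,9,11,13-hexaen-1-yl]oxy}diphenylsilane | CC(C)(C)[Si](OC/C(C)=C/C(CC)=C\[C@@H](C)/C=C(C)/C=C(CC)/C=C(C)/C=C/c1ccccc1)(c1ccccc1)c1ccccc1 | intermediate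
33 | (2E,4Z,6S,7E,9E,11E,13E)-4,10-diethyl-2,6,8,12-tetramethyl-14-phenyltetradeca-2,4,7,9,11,13-hexaen-1-ol | OC/C(C)=C/C(CC)=C\[C@@H](C)/C=C(C)/C=C(CC)/C=C(C)/C=C/c1ccccc1 | intermediate
34 | (2E,4Z,6S,7E,9E,11E,13E)-4,10-diethyl-2,6,8,12-tetramethyl-14-phenyltetradeca-2,4,7,9,11,13-hexaenal (linear hexaenal) | O=C/C(C)=C/C(CC)=C\[C@@H](C)/C=C(C)/C=C(CC)/C=C(C)/C=C/c1ccccc1 | intermediate (not isolated)
35 | (1R,3aR,4R,5S,7aS)-3,5-diethyl-1,4,7-trimethyl-5-[(1E,3E)-2-methyl-4-phenylbuta-1,3-dien-1-yl]-3a,4,5,7a-tetrahydro-1H-indene-4-carbaldehyde | CCC1=C[C@@H](C)[C@@H]2C(C)=C[C@@](/C=C(C)/C=C/c3ccccc3)(CC)[C@](C)(C=O)[C@@H]12 | intermediate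
36 | (1R,3aR,4R,5S,7aS)-3,5-diethyl-1,4,7-trimethyl-5-[(1E,3E)-2-methyl-4-phenylbuta-1,3-dien-1-yl]-3a,4,5,7a-tetrahydro-1H-indene-4-carboxylic acid | CCC1=C[C@@H](C)[C@@H]2C(C)=C[C@@](/C=C(C)/C=C/c3ccccc3)(CC)[C@](C)(C(=O)O)[C@@H]12 | target

**Totals and risks**

Total step count: 26. Longest linear sequence: 26 steps (1 → 36); 5, 13, 24 and 31 enter as purchased building blocks.

Three steps most likely to fail:

Step 8 (Wittig opening of lactol 12). The open-chain enal 14 is present only in small amount, so the reaction may be slow. The hydroxyl of 15 can also add back to the dienoate (oxa-Michael), and some Z→E leakage is possible. Fallback: setting out from lactone 11, the ring is opened with the aluminium amide from MeNH(OMe)·HCl and Me3Al to (2Z,4R)-2-ethyl-5-hydroxy-N-methoxy-N,4-dimethylpent-2-enamide F1, which is silylated at once (TBSCl, imidazole) to its TBS ether F2 and reduced with DIBAL-H (THF, −78 °C) to (2Z,4R)-5-(TBSO)-2-ethyl-4-methylpent-2-enal F3. This enal cannot close to a lactol and has no free hydroxyl, and ylide 13 (CH2Cl2, 40 °C) converts it to 16, where the route is rejoined (steps 7–9 replaced).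

Step 14 (Wittig on aldehyde 20). The α-stereocentre of this β,γ-unsaturated aldehyde can epimerise, or the olefin can move into conjugation, during a slow reaction with the weakly basic ylide. Fallback: setting out from 20, the aldehyde is consumed within minutes at −78 °C in a base-free Mukaiyama aldol with the trimethylsilyl ketene acetal of ethyl propanoate and BF3·OEt2 to give ethyl (4R,5Z,7E)-9-(TBDPSO)-6-ethyl-3-hydroxy-2,4,8-trimethylnona-5,7-dienoate F4. This is mesylated (MsCl, Et3N) to the corresponding methanesulfonate F5 and eliminated with DBU (E1cB, thermodynamic E olefin) to 21, where the route is rejoined.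

Step 25 (oxidation and intramolecular Diels–Alder). The (2E,4Z)-dienal 34 may isomerise at C4=C5 or undergo a 1,5-hydrogen shift from C6 before it cyclises, and the thermal endo:exo ratio of the free aldehyde is not guaranteed. Fallback: setting out from 33, the alcohol is oxidised with MnO2 at 0 °C and the crude aldehyde is taken straight into a Pinnick oxidation at 0 °C to give the configurationally more robust open-chain (2E,4Z,6S,7E,9E,11E,13E)-4,10-diethyl-2,6,8,12-tetramethyl-14-phenyltetradeca-2,4,7,9,11,13-hexaenoic acid F6. The cycloaddition is then run on the acid itself (PhMe, BHT, 70 °C, or as its sodium salt in water) and arrives directly at 36, replacing steps 25 and 26.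

**Further compounds**

F1 | step 8 | (2Z,4R)-2-ethyl-5-hydroxy-N-methoxy-N,4-dimethylpent-2-enamide | CON(C)C(=O)/C(CC)=C\[C@@H](C)CO
F2 | step 8 | (2Z,4R)-5-(TBSO)-2-ethyl-N-methoxy-N,4-dimethylpent-2-enamide | CON(C)C(=O)/C(CC)=C\[C@@H](C)CO[Si](C)(C)C(C)(C)C
F3 | step 8 | (2Z,4R)-5-(TBSO)-2-ethyl-4-methylpent-2-enal | O=C/C(CC)=C\[C@@H](C)CO[Si](C)(C)C(C)(C)C
F4 | step 14 | ethyl (4R,5Z,7E)-9-(TBDPSO)-6-ethyl-3-hydroxy-2,4,8-trimethylnona-5,7-dienoate (C2/C3 epimer mixture) | CC(C)(C)[Si](OC/C(C)=C/C(CC)=C\[C@@H](C)C(O)C(C)C(=O)OCC)(c1ccccc1)c1ccccc1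
F5 | step 14 | ethyl (4R,5Z,7E)-9-(TBDPSO)-6-ethyl-3-(methanesulfonyloxy)-2,4,8-trimethylnona-5,7-dienoate | CC(C)(C)[Si](OC/C(C)=C/C(CC)=C\[C@@H](C)C(OS(C)(=O)=O)C(C)C(=O)OCC)(c1ccccc1)c1ccccc1
F6 | step 25 | (2E,4Z,6S,7E,9E,11E,13E)-4,10-diethyl-2,6,8,12-tetramethyl-14-phenyltetradeca-2,4,7,9,11,13-hexaenoic acid | OC(=O)/C(C)=C/C(CC)=C\[C@@H](C)/C=C(C)/C=C(CC)/C=C(C)/C=C/c1ccccc1
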